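The route rests on building the benzene ring (C1'–C6') of the target from a four-carbon and a two-carbon piece: 3-methoxycyclobut-2-en-1-one supplies C2', C5', C6' and C1', a prenyl-bearing silyl ynol ether supplies C3' and C4'. One thermal cascade forms three ring bonds and delivers the 1,3,5-trioxygenated arene with the prenyl group at C3' between the C2' and C4' oxygens and para to the C6' methyl ether, leaving C1' and C5' as CH. Desilylation makes these two positions equivalent, so one ortho-lithiation/acylation with the (R)-Weinreb amide and one Mannich-type methylene coupling to the pyrone finish the molecule.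

Key step: step 4

Remark: the benzene ring is numbered C1' (CH2 bridge), C2' (OH), C3' (prenyl), C4' (OH), C5' (acyl), C6' (OMe); the acyl stereocentre of the target is R, is bought with (R)-2-methylbutanoic acid and is never made or broken; methoxyethyne and ketene are assumed to need preparation.

Step 1
Reactants: 1 chloroacetaldehyde dimethyl acetal
Product: 3 methoxyethyne, via sodium methoxyethynide 2 (not isolated)
Conditions: NaNH2 (3 equiv), liq. NH3, −33 °C; NH3 evaporated; cold sat. aq. NaCl, −20 °C; product distilled into a cold trap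
Reagents that add atoms: none
Why: Twofold base-induced β-elimination (loss of methanol, then of HCl) by NaNH2 gives the sodium alkynide, which cold brine protonates, the classical dehydrohalogenation route to alkoxyalkynes.

Step 2
Reactants: 3 methoxyethyne; 4 acetone
Product: 6 3-methoxycyclobut-2-en-1-one, via ketene 5 (not isolated)
Conditions: 4, hot-wire pyrolysis (ketene lamp, ca. 700 °C); gas stream passed into 3, CH2Cl2, −10 → 0 °C
Reagents that add atoms: none
Why: Thermal [2+2] cycloaddition of ketene with the electron-rich alkoxyalkyne, whose unsubstituted carbon attacks the ketene carbonyl carbon, should give the 3-alkoxycyclobutenone as the only regioisomer.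

Step 3
Reactants: 7 ethyl 4-methylpent-3-enoate
Product: 10 triisopropyl[(5-methylhex-4-en-1-yn-1-yl)oxy]silane, via dibromo enolate 8 (not isolated), via lithium ynolate 9 (not isolated)
Conditions: CH2Br2, LiTMP (lithium 2,2,6,6-tetramethylpiperidide), THF, −78 °C; 7; n-BuLi, −78 °C → rt; i-Pr3SiCl, −78 °C → rt
Reagents that add atoms: dibromomethane, BrCBr; chlorotriisopropylsilane, CC(C)[Si](Cl)(C(C)C)C(C)C
Why: Kowalski ynolate synthesis, in which LiCHBr2 adds to the ester, bromine–lithium exchange on the derived dibromo enolate triggers a 1,2-shift of the allylic CH2 group to give the ynolate, and the bulky silyl chloride traps it on oxygen.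

Step 4
Reactants: 6 3-methoxycyclobut-2-en-1-one; 10 triisopropyl[(5-methylhex-4-en-1-yn-1-yl)oxy]silane
Product: 14 5-methoxy-2-(3-methylbut-2-en-1-yl)-3-[(triisopropylsilyl)oxy]phenol, via vinylketene 11 (not isolated), via vinylcyclobutenone 12 (not isolated), via dienylketene 13 (not isolated)
Conditions: toluene, 80 °C then 110 °C, sealed tube, argon
Reagents that add atoms: none
Why: Heating opens 6 by a four-electron electrocyclic reaction to (1-methoxyvinyl)ketene 11, which adds across its C=C bond to the ynol ether in a thermal [2+2] cycloaddition to give 4-vinylcyclobutenone 12 (bonds C2'–C3' and C4'–C5'). A second four-electron opening gives dienylketene 13, and a six-electron disrotatory electrocyclisation then closes the six-membered carbocycle by forming C1'–C2', after which the cyclohexadienone tautomerises to phenol 14. The closest known reaction type is the Danheiser benzannulation of cyclobutenones with siloxyalkynes, here with a 3-alkoxycyclobutenone as the ketene source. No stereocentre is formed. The step needs regioselectivity in the [2+2] addition, and the polarised ynol ether secures it, because its nucleophilic prenyl-bearing carbon bonds to the electrophilic ketene carbonyl carbon, which puts prenyl between OH and OSi and para to OMe. The alkoxy donor stabilises the cyclobutenone, so the second heating stage at 110 °C is planned to drive both ring openings.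

Step 5
Reactants: 14 5-methoxy-2-(3-methylbut-2-en-1-yl)-3-[(triisopropylsilyl)oxy]phenol
Product: 16 5-methoxy-1,3-bis(methoxymethoxy)-2-(3-methylbut-2-en-1-yl)benzene, via resorcinol 15 (not isolated)
Conditions: TBAF, THF, 0 °C; then NaH, MOMCl, 0 °C → rt
Reagents that add atoms: chloromethyl methyl ether, COCCl
Why: Fluoride-induced cleavage of the aryl silyl ether followed by Williamson-type etherification of both phenoxides gives an arene with a mirror plane through C3' and C6', in which the two aromatic CH positions are equivalent.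

Step 6
Reactants: 17 (R)-2-methylbutanoic acid
Product: 19 (2R)-N-methoxy-N,2-dimethylbutanamide, via acyl imidazole 18 (not isolated)
Conditions: CDI, CH2Cl2, 0 °C → rt; then MeNH(OMe)·HCl, rt
Reagents that add atoms: N,O-dimethylhydroxylamine hydrochloride, CNOC.Cl
Why: Amide coupling through the acyl imidazole is a near-neutral activation that should not enolise the α-carbon, so the R configuration of the acid is carried over unchanged.

Step 7
Reactants: 16 5-methoxy-1,3-bis(methoxymethoxy)-2-(3-methylbut-2-en-1-yl)benzene; 19 (2R)-N-methoxy-N,2-dimethylbutanamide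
Product: 21 (2R)-1-[6-methoxy-2,4-bis(methoxymethoxy)-3-(3-methylbut-2-en-1-yl)phenyl]-2-methylbutan-1-one, via aryllithium 20 (not isolated)
Conditions: n-BuLi, TMEDA, THF, −20 → 0 °C; then 19, −78 → 0 °C; aq. NH4Cl
Reagents that add atoms: none
Why: Directed ortho-metalation places lithium between the OMOM and OMe groups (either CH gives the same aryllithium), and Weinreb ketone synthesis through the chelated tetrahedral adduct releases the ketone only on work-up, leaving the existing R stereocentre untouched.

Step 8
Reactants: 21 (2R)-1-[6-methoxy-2,4-bis(methoxymethoxy)-3-(3-methylbut-2-en-1-yl)phenyl]-2-methylbutan-1-one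
Product: 22 (2R)-1-[2,4-dihydroxy-6-methoxy-3-(3-methylbut-2-en-1-yl)phenyl]-2-methylbutan-1-one
Conditions: HCl (ca. 1 M), MeOH, rt
Reagents that add atoms: none
Why: Acid-catalysed acetal methanolysis removes both MOM groups at room temperature, conditions chosen to be too mild to protonate the prenyl alkene or to enolise the ketone α-carbon.

Step 9
Reactants: 23 pentan-3-one
Product: 24 (Z)-trimethyl(pent-2-en-3-yloxy)silane
Conditions: Me3SiCl, Et3N, DMF, 80 °C
Reagents that add atoms: chlorotrimethylsilane, C[Si](C)(C)Cl
Why: Thermodynamic silyl enol ether formation on a symmetrical ketone can give only one regioisomer, and the alkene geometry (Z expected, E equally usable) is lost in the next step.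

Step 10
Reactants: 24 (Z)-trimethyl(pent-2-en-3-yloxy)silane; 25 malonyl dichloride
Product: 27 6-ethyl-4-hydroxy-5-methyl-2H-pyran-2-one, via diketo acid chloride 26 (not isolated)
Conditions: Et2O, −20 °C → rt
Reagents that add atoms: none
Why: Acylative pyrone annulation, in which C-acylation of the silyl enol ether by one acid chloride is followed by O-acylation of the ketone enol by the other and enolisation to the 4-hydroxy-2-pyrone.

Step 11
Reactants: 22 (2R)-1-[2,4-dihydroxy-6-methoxy-3-(3-methylbut-2-en-1-yl)phenyl]-2-methylbutan-1-one; 27 6-ethyl-4-hydroxy-5-methyl-2H-pyran-2-one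
Product: 30 3-{[2,4-dihydroxy-6-methoxy-3-(3-methylbut-2-en-1-yl)-5-[(2R)-2-methylbutanoyl]phenyl]methyl}-6-ethyl-4-hydroxy-5-methyl-2H-pyran-2-one, via Mannich base 28 (not isolated), via methylidene pyrandione 29 (not isolated)
Conditions: 27, CH2=NMe2+ I− (1 equiv), MeCN, rt; then 22, 40 °C
Reagents that add atoms: N,N-dimethylmethyleneiminium iodide (Eschenmoser's salt), C=[N+](C)C.[I-]
Why: Mannich reaction at C3 of the pyrone, loss of dimethylamine to the 3-methylidene pyrandione and Friedel–Crafts-type conjugate addition of C1' of 22, the only free aromatic CH and one activated by an ortho and a para hydroxyl, should form the methylene bridge under near-neutral conditions that spare the stereocentre.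

Compound list
1 | chloroacetaldehyde dimethyl acetal (2-chloro-1,1-dimethoxyethane) | COC(CCl)OC | starting material
2 | sodium methoxyethynide | [Na+].[C-]#COC | intermediate
3 | methoxyethyne | COC#C | intermediate
4 | acetone | CC(C)=O | starting material
5 | ketene | C=C=O | intermediate
6 | 3-methoxycyclobut-2-en-1-one | COC1=CC(=O)C1 | intermediate
7 | ethyl 4-methylpent-3-enoate | CCOC(=O)CC=C(C)C | starting material
8 | lithium 1,1-dibromo-5-methylhexa-1,4-dien-2-olate | [Li+].[O-]C(CC=C(C)C)=C(Br)Br | intermediate
9 | lithium 5-methylhex-4-en-1-yn-1-olate | [Li+].[O-]C#CCC=C(C)C | intermediate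
10 | triisopropyl[(5-methylhex-4-en-1-yn-1-yl)oxy]silane | CC(C)=CCC#CO[Si](C(C)C)(C(C)C)C(C)C | intermediate
11 | 3-methoxybuta-1,3-dien-1-one, (1-methoxyvinyl)ketene | COC(=C)C=C=O | intermediate
12 | 4-(1-methoxyethenyl)-2-(3-methylbut-2-en-1-yl)-3-[(triisopropylsilyl)oxy]cyclobut-2-en-1-one (racemic) | COC(=C)C1C(=O)C(CC=C(C)C)=C1O[Si](C(C)C)(C(C)C)C(C)C | intermediate
13 | (3E)-5-methoxy-2-(3-methylbut-2-en-1-yl)-3-[(triisopropylsilyl)oxy]hexa-1,3,5-trien-1-one | O=C=C(CC=C(C)C)/C(O[Si](C(C)C)(C(C)C)C(C)C)=C\C(=C)OC | intermediate
14 | 5-methoxy-2-(3-methylbut-2-en-1-yl)-3-[(triisopropylsilyl)oxy]phenol | COc1cc(O)c(CC=C(C)C)c(O[Si](C(C)C)(C(C)C)C(C)C)c1 | intermediate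
15 | 5-methoxy-2-(3-methylbut-2-en-1-yl)benzene-1,3-diol | COc1cc(O)c(CC=C(C)C)c(O)c1 | intermediate
16 | 5-methoxy-1,3-bis(methoxymethoxy)-2-(3-methylbut-2-en-1-yl)benzene | COCOc1cc(OC)cc(OCOC)c1CC=C(C)C | intermediate
17 | (R)-2-methylbutanoic acid | CC[C@@H](C)C(=O)O | starting material
18 | (2R)-1-(1H-imidazol-1-yl)-2-methylbutan-1-one | CC[C@@H](C)C(=O)n1ccnc1 | intermediate
19 | (2R)-N-methoxy-N,2-dimethylbutanamide | CC[C@@H](C)C(=O)N(C)OC | intermediate
20 | [6-methoxy-2,4-bis(methoxymethoxy)-3-(3-methylbut-2-en-1-yl)phenyl]lithium | [Li]c1c(OC)cc(OCOC)c(CC=C(C)C)c1OCOC | intermediate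
21 | (2R)-1-[6-methoxy-2,4-bis(methoxymethoxy)-3-(3-methylbut-2-en-1-yl)phenyl]-2-methylbutan-1-one | CC[C@@H](C)C(=O)c1c(OC)cc(OCOC)c(CC=C(C)C)c1OCOC | intermediate
22 | (2R)-1-[2,4-dihydroxy-6-methoxy-3-(3-methylbut-2-en-1-yl)phenyl]-2-methylbutan-1-one | CC[C@@H](C)C(=O)c1c(OC)cc(O)c(CC=C(C)C)c1O | intermediate
23 | pentan-3-one | CCC(=O)CC | starting material
24 | (Z)-trimethyl(pent-2-en-3-yloxy)silane | C/C=C(/CC)O[Si](C)(C)C | intermediate
25 | malonyl dichloride | O=C(Cl)CC(=O)Cl | starting material
26 | 4-methyl-3,5-dioxoheptanoyl chloride (racemic) | CCC(=O)C(C)C(=O)CC(=O)Cl | intermediate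
27 | 6-ethyl-4-hydroxy-5-methyl-2H-pyran-2-one | CCc1oc(=O)cc(O)c1C | intermediate
28 | 3-[(dimethylamino)methyl]-6-ethyl-4-hydroxy-5-methyl-2H-pyran-2-one | CCc1oc(=O)c(CN(C)C)c(O)c1C | intermediate
29 | 6-ethyl-5-methyl-3-methylidene-2H-pyran-2,4(3H)-dione | CCC1=C(C)C(=O)C(=C)C(=O)O1 | intermediate
30 | 3-{[2,4-dihydroxy-6-methoxy-3-(3-methylbut-2-en-1-yl)-5-[(2R)-2-methylbutanoyl]phenyl]methyl}-6-ethyl-4-hydroxy-5-methyl-2H-pyran-2-one | CCc1oc(=O)c(Cc2c(O)c(CC=C(C)C)c(O)c(C(=O)[C@H](C)CC)c2OC)c(O)c1C | target

Total step count: 11. Longest linear sequence: 7 steps (steps 1, 2, 4, 5, 7, 8, 11).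

Steps most likely to fail

Step 4. The donor-stabilised cyclobutenone may open only at temperatures at which the vinylketene is consumed by oligomerisation or by O-acylation of the phenol already formed, so that the cascade stalls before ring closure. The fallback sets out from ynol ether 10 and comes back at phenol 14; it generates the same vinylketene photochemically at room temperature. Commercial 3,3-dimethoxybutan-2-one should lose methanol on acid-catalysed distillation to give 3-methoxybut-3-en-2-one F1. Its lithium enolate (LiN(SiMe3)2, THF, −78 °C) is trifluoroacetylated with 2,2,2-trifluoroethyl trifluoroacetate to 1,1,1-trifluoro-5-methoxyhex-5-ene-2,4-dione F2. Detrifluoroacetylative diazo transfer with MsN3 and Et3N then gives 1-diazo-3-methoxybut-3-en-2-one F3. Irradiating F3 with 10 in CH2Cl2 should trigger a photochemical Wolff rearrangement to vinylketene 11, which is expected to continue through 12 and 13 to 14 on gentle warming.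

Step 7. Addition of the hindered, doubly ortho-substituted aryllithium to the α-branched amide may be slow, so that proton transfer from the amide α-carbon or from the doubly activated prenyl CH2 returns starting arene instead of ketone. The fallback sets out from amide 19 and aryllithium 20 and comes back at ketone 21; it replaces acyl substitution by carbonyl addition and oxidation. Reduction of 19 with diisobutylaluminium hydride (i-Bu2AlH) at −78 °C gives (2R)-2-methylbutanal F4, used cold and at once. F4 is added to 20 at −78 °C to give (2R)-1-[6-methoxy-2,4-bis(methoxymethoxy)-3-(3-methylbut-2-en-1-yl)phenyl]-2-methylbutan-1-ol F5 as a mixture of carbinol epimers. Buffered Dess–Martin oxidation of F5 should give 21.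

Step 11. The methylidene pyrandione may be trapped by a second pyrone faster than by the acyl-deactivated arene, so that self-coupling to a methylene-bis-pyrone outruns the cross-coupling. The fallback sets out from ketone 22 and comes back at target 30; it puts the methylene on the arene first. Mannich reaction of 22 with Eschenmoser's salt at its single free aromatic CH gives (2R)-1-{3-[(dimethylamino)methyl]-4,6-dihydroxy-2-methoxy-5-(3-methylbut-2-en-1-yl)phenyl}-2-methylbutan-1-one F6. Heating F6 with 27 in dioxane should expel dimethylamine to give the ortho-quinone methide 3-hydroxy-5-methoxy-6-methylidene-2-(3-methylbut-2-en-1-yl)-4-[(2R)-2-methylbutanoyl]cyclohexa-2,4-dien-1-one F7. Conjugate addition of pyrone C3 to F7 should then give 30.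

Further compounds
F1 | step 4 | 3-methoxybut-3-en-2-one | CC(=O)C(=C)OC
F2 | step 4 | 1,1,1-trifluoro-5-methoxyhex-5-ene-2,4-dione | COC(=C)C(=O)CC(=O)C(F)(F)F
F3 | step 4 | 1-diazo-3-methoxybut-3-en-2-one | COC(=C)C(=O)C=[N+]=[N-]
F4 | step 7 | (2R)-2-methylbutanal | CC[C@@H](C)C=O
F5 | step 7 | (2R)-1-[6-methoxy-2,4-bis(methoxymethoxy)-3-(3-methylbut-2-en-1-yl)phenyl]-2-methylbutan-1-ol (mixture of C1 epimers) | CC[C@@H](C)C(O)c1c(OC)cc(OCOC)c(CC=C(C)C)c1OCOC
F6 | step 11 | (2R)-1-{3-[(dimethylamino)methyl]-4,6-dihydroxy-2-methoxy-5-(3-methylbut-2-en-1-yl)phenyl}-2-methylbutan-1-one | CC[C@@H](C)C(=O)c1c(OC)c(CN(C)C)c(O)c(CC=C(C)C)c1O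
F7 | step 11 | 3-hydroxy-5-methoxy-6-methylidene-2-(3-methylbut-2-en-1-yl)-4-[(2R)-2-methylbutanoyl]cyclohexa-2,4-dien-1-one | C=C1C(=O)C(CC=C(C)C)=C(O)C(C(=O)[C@H](C)CC)=C1OC
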